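The data stem from a simulated flask for substances that don't exist; noise was put on by code.

How much product, substrate and by-product stand in this flask after 12 min?

- concentration of product at 12 min, in mM
- concentration of substrate at 12 min, in mM
- concentration of by-product at 12 min, in mM

common to all: substrate 13 mM; free catalyst 0.13 mM

| run | coupling partner | remark | time |
|---|---|---|---|
| south | 25 mM (in portions, 2) | run made earlier; portions every 80 s |  |
| flask | 12.3 mM (in portions, 2) | the portions of coupling partner follow each other after 80 s, the first at the start | 12 min |

- reactions considered so far: substrate + free catalyst <-> catalyst intermediate A; catalyst intermediate A -> catalyst intermediate B; coupling partner + catalyst intermediate B -> catalyst intermediate C; catalyst intermediate C -> by-product + catalyst intermediate D; catalyst intermediate D -> catalyst intermediate E; catalyst intermediate E -> free catalyst + product; catalyst intermediate D -> spent catalyst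

- south (time / min: product / %, substrate / %): 0.250: 0.4, 98.9; 0.417: 0.5, 99.3; 0.667: 1.0, 97.4; 1.00: 1.9, 97.0; 1.50: 2.9, 96.3; 2.50: 5.2, 93.5; 4.00: 10.2, 90.8

(each reading ± 0.5 percentage points)

I ask first where the flask must end, then how fast it goes there. Each round of the catalyst takes one substrate and one coupling partner and gives one by-product and one product. The coupling partner, at 12.3 mM against 13 mM of substrate, is the limiting reagent, so the ceiling of [product] in this flask is 12.3 mM.

Now I read the south run row by row. The row at 1.00 min stands before that run's second portion, with a charge so far of 12.5 mM, close to the 12.3 mM this flask is charged to. Its 1.9% of product on 13 mM of substrate gives a rate of 0.247 mM min⁻¹, a rough figure, since the reading carries a scatter of 0.5 percentage points.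

The rows from 1.50 min to 4.00 min, after the second portion, give 0.380 mM min⁻¹. That reading is 1.54 times the first rate on twice the charge, so in these readings of the south run the rate grows less than in proportion to the partner. As an estimate I therefore hold the first rate constant in this flask, where it uses about a quarter of the partner, and I pass over the first 11.1% of the time, when this flask has had its first portion and not its whole charge.

Ceiling over rate gives 49.8 min. I call this the filling time, the limiting charge divided by the rate read from the south run on about that charge. This flask is read at 24.1% of its filling time, so I expect [product] near 2.96 mM, [by-product] the same, and [substrate] near 10.0 mM.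

The forecast is lower on product, 2.4 mM against my 2.96 mM, with 10.5 mM of substrate and 2.5 mM of by-product, in its words “Allowing for unseen deactivation”.

The flask gives [product] 3.17 mM, [substrate] 9.74 mM and [by-product] 3.18 mM.

    substrate + free catalyst ⇌ catalyst intermediate A (K = 430 M⁻¹, k = 670 M⁻¹ min⁻¹)
    catalyst intermediate A → catalyst intermediate B (k = 11.0 min⁻¹)
    coupling partner + catalyst intermediate B → catalyst intermediate C (k = 1000 M⁻¹ min⁻¹)
    catalyst intermediate C → by-product + catalyst intermediate D (k = 9.20 min⁻¹)
    catalyst intermediate D → catalyst intermediate E (k = 53.0 min⁻¹)
    catalyst intermediate E → free catalyst + product (k = 97.0 min⁻¹)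
    catalyst intermediate D → spent catalyst (k = 0.0210 min⁻¹)

That product is 25.8% of the ceiling, at 24.1% of the filling time. The neighbour is this same flask left until 50 min, which is 1.00 filling times, where the straight line stands at the ceiling of 12.3 mM. The neighbour holds [product] 9.87 mM, which is 80.2% of the ceiling, so its average rate is 0.197 mM min⁻¹, slower than the 0.247 mM min⁻¹ read from the south run. Its [coupling partner] stands at 19.6% of its charge.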